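## The problem

The target 34 is a 12,6-germacranolide: a ten-membered carbocycle (C1–C10) trans-fused at C6/C7 to an α-methylene-γ-butyrolactone (O–C6, C7–C11(=C13)–C12=O), with a trisubstituted C4=C5 alkene whose ring bonds are cis (Z). Its six stereocentres fall into three groups that are insulated from one another: the anti pair C2(OAc)/C3(OH), the trans ring fusion C6/C7, and the syn pair C9(O-angeloyl)/C10(CH3). C10 can bias C9 (Felkin–Anh) and a closed transition state can tie C6 to C7, but no reliable acyclic relay runs across the C1 and C8 methylenes or across the alkene. The remaining relationships therefore need reagent control or a transfer of chirality. Closure of a ten-membered ring is penalised by entropy and transannular strain, and the Z alkene must be compatible with that ring. The α-methylene lactone and the angelate are Michael acceptors, the angelate isomerises to the tiglate under base or nucleophiles, the C2 acetate can migrate to a free C3 hydroxyl, and the allylic C3 and C6 oxygens ionise under acid. The acyl groups and the lactone therefore come late. The enabling feature is the array C2(O)–C3(O)–C4(CH3)=C5–C6 inside the ring: a homoallylic alcohol with an anti-1,2-dioxygen pattern and a Z alkene, which is the retron of the addition of a C2 aldehyde to an (E)-γ-alkoxyallylboron unit that carries boron on C5.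

## Retrosynthesis

**Acyl groups and the C3 ether (34 ⇒ 33 ⇒ 32 ⇒ 31).** The C3–O benzyl bond, the C9 ester bond and the C9–O silyl bond are cut. The angelate is placed after all boron, copper and hydride chemistry because it would not survive them. The 4-methoxybenzyl ether on C3 is removed last, so that no free hydroxyl sits next to the C2 acetate while bases are in use. The forward steps must acylate a hindered alcohol without Z-to-E isomerisation and cleave one benzylic ether oxidatively.

**Lactone (31 ⇒ 29 ⇒ 28 ⇒ 27).** The C12–O6 acyl bond is cut and C12 is lowered to the alcohol level, giving the 2-methylene-1,4-diol 29. The C2 acetate is put on at 27, where C2–OH is the only free hydroxyl. Carrying the lactone earlier is rejected on two counts. The methylene lactone would add boryl-copper, and even a saturated lactone would turn C6–O into an allylic carboxylate that competes with the acetal as leaving group. C9 keeps its tert-butyldimethylsilyl ether through the oxidation so that only the five-membered lactone can form.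

**Ring (27 ⇒ 25), the key cut.** The C2–C3 bond is cut. The ring opens to an acyclic chain, two stereocentres and the alkene geometry disappear, and one boron-bearing stereocentre (C5) appears. The neighbouring cuts are weaker. C3–C4 would create one centre under substrate control only. C4=C5 (metathesis) would create no stereocentre and leave the geometry to the ring. C6–C7 is better made intermolecularly. The forward reaction must close the ring faster than it oligomerises and must pass through the chair with C6 axial.

**Boron and aldehyde (25 ⇒ 24 ⇒ 23).** The C2 aldehyde is traced to a tert-butyl ester, reduced only after boron is in place because boryl-copper adds to aldehydes. The C5–B bond and the E enol ether are traced to the allyl bis(4-methoxybenzyl) acetal 23 by an SN2′ boryl substitution. This removes the C5 stereocentre; the forward step has to choose one face of C5.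

**Chain union (23 ⇒ 22 ⇒ 14 + 21).** The C6–C7 bond is cut between the Z enal 21 and the allyltrichlorosilane 14. One step then gives both stereocentres, the exocyclic methylene and the C12 oxygen in its final place. A C5–C6 cut would need an epimerisable α-branched β,γ-unsaturated aldehyde. Aldol cuts would put the carbonyl on the wrong carbon (C8 or C11). The forward reaction must be anti-selective, which the geometry of 14 provides through a closed transition state. It must also be face-selective, which needs a chiral catalyst because the stereocentres of 14 are remote.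

**Allyl unit (14 ⇒ 13 ⇒ 12 ⇒ 11 ⇒ 7 + 10).** The C7=C11 alkene is cut by cross-metathesis between the terminal alkene 7 and the 2-substituted acrolein 10. The preference of the enal for the E geometry places the formyl carbon (later C13, the silicon-bearing carbon) trans to C8, which is the geometry the anti addition needs. Two functional-group changes (12, 13) lead to 14.

**C9/C10 fragment (7 ⇒ 6 ⇒ 5 ⇒ 4 ⇒ 3 ⇒ 1 + 2).** The C8–C9 bond is cut by an aldehyde allylation, matched with the Felkin–Anh preference of 5. The C10–C1 bond is cut by an auxiliary-controlled enolate alkylation of 1 with 2. This brings C1 and C2 in the first step, with C2 already at the ester level from which the aldehyde is later unveiled. Chiral-pool C4 synthons that end at C1 would need a separate one-carbon homologation.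

**Enal (21 ⇒ 20 ⇒ 17 + 19; 17 ⇒ 16 ⇒ 15; 19 ⇒ 18; 10 ⇒ 9 ⇒ 8).** The C5–C6 bond is cut by formylation of an alkenyllithium. The two acetal C–O bonds are cut by acetalisation of 17 with two equivalents of the silyl ether 19. The C4–CH3 bond is cut by anti carbomagnesiation of 15, which fixes the Z geometry. A butenolide precursor would hold the same geometry but costs more redox and protection steps.

## Roads not taken

Alternative 1: Here the C4–C9 bond is reconnected in the retrosynthetic sense, so the ten-membered ring is hidden in a cis-fused six/six framework. In the forward sense an alkoxide on C9 expels a sulfonate on C5, the C4–C9 bond breaks, and the ketone A1 appears with the Z alkene.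
- Merits: the ring is unveiled, not closed, so there is no entropic penalty. The alkene geometry follows from an antiperiplanar arrangement, and fragmentations to cyclodecenones are a known reaction class. In certainty of ring formation this road is better than the chosen one.
- Weak points: the bicyclic framework itself is a long synthesis (tertiary C9 alcohol, quaternary C4, antiperiplanar C5 sulfonate, oxygens on C2, C3 and C6, the C7 branch). A1 still needs a diastereoselective reduction at C9 on a flexible ring next to an epimerisable C10. Its isopropenyl group has no C12 oxygen, so an allylic oxidation must distinguish C12 from the allylic positions of C4=C5. Its acetonide leaves C2 and C3 undifferentiated.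
- Against it the chosen plan sets a convergent chain, C9 and the C12 oxygen in place before the ring exists, and a ring-forming step that also differentiates C2 from C3.

Alternative 2: The C3–C4 bond is cut. An open chain that already carries the lactone, the angelate, a C3 aldehyde and a Z iodoalkene at C4 would be treated with CrCl2 and a catalytic amount of NiCl2; the alkenylchromium species formed at C4 attacks the aldehyde and the ring closes to A2.
- Merits: this ring closure has close precedent for medium rings and tolerates the lactone and the angelate, so A2 is only a few steps from 34. The alkene geometry is carried in, not created. In precedent and in late-stage convergence this road is better than the chosen one.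
- Weak points: only one stereocentre is formed, under substrate control by an α-silyloxy aldehyde inside a macrocyclic transition state whose sense is hard to predict. The aldehyde is epimerisable. A2 has the free hydroxyl on C3 and the silyl ether on C2, the reverse of what the acetate needs, so protecting groups must be exchanged. A large excess of a divalent chromium salt is required.
- Against it the chosen plan sets two stereocentres and the alkene in one closed transition state governed by a defined C5 centre, and leaves exactly the C2 hydroxyl free.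

Alternative 3: The C6–C7 bond is cut and an O–C13 bond is added, giving a 13-membered diallylic ether. Tin–lithium exchange at C6 triggers a [2,3]-Wittig shift that contracts the ring to the cyclodecenol A3.
- Merits: one step forms C6–C7 with both stereocentres and the 2-substituted allyl branch, a bond the chosen route must make with a chiral catalyst. Ring contraction of such ethers to ten-membered carbocycles is a known reaction class, so the precedent for the ring size is closer than for the chosen key step.
- Weak points: a 13-membered ether must be closed first. The C6 carbanion is allylic, hence configurationally labile and ambident ([1,2] shift, attack through C4). The stereochemical outcome rests on the conformation of the macrocycle. The strongly basic conditions exclude all esters. The C2/C3 diol is carried as an acetonide and must be differentiated afterwards.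
- Against it the chosen plan sets chirality transfer from a configurationally stable C–B centre under neutral conditions, no preliminary macrocycle, and a differentiated diol.

Key step: step 21

Remark: locants C1–C13 are those of the germacrane skeleton of 34 and are used for all intermediates. Chiral reagents are specified by the face they must attack; the antipode named is the one expected to do so.

## Route

Step 1
Reactants: 1 (4R)-4-benzyl-3-propanoyl-1,3-oxazolidin-2-one; 2 tert-butyl bromoacetate
Product: 3 tert-butyl (3S)-4-[(4R)-4-benzyl-2-oxo-1,3-oxazolidin-3-yl]-3-methyl-4-oxobutanoate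
Conditions: NaN(SiMe3)2, THF, −78 °C; then 2, −78 → −40 °C
Reagents that add atoms: none
Why: Evans alkylation; the chelated Z sodium enolate is alkylated on the face opposite the benzyl group, which sets C10 (S) and brings in C1 and C2 at the ester level.

Step 2
Reactants: 3 alkylated imide
Product: 4 tert-butyl (3S)-4-hydroxy-3-methylbutanoate
Conditions: LiBH4, MeOH (1 equiv), THF, 0 °C
Reagents that add atoms: none
Why: Reductive removal of the auxiliary; the activated imide carbonyl is reduced while the hindered tert-butyl ester is left, and the oxazolidinone is recovered.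

Step 3
Reactants: 4 hydroxy ester
Product: 5 tert-butyl (3S)-3-methyl-4-oxobutanoate
Conditions: Dess–Martin periodinane, NaHCO3, CH2Cl2, 0 °C; used at once
Reagents that add atoms: none
Why: Dess–Martin oxidation under buffered, non-basic conditions should keep the α-stereocentre intact.

Step 4
Reactants: 5 aldehyde
Product: 6 tert-butyl (3S,4S)-4-hydroxy-3-methylhept-6-enoate
Conditions: (−)-Ipc2B(allyl) (from (−)-Ipc2BOMe and allylMgBr, salt-free), Et2O, −78 °C; then pH 7 buffer, H2O2, 0 °C
Reagents that add atoms: (−)-B-allyldiisopinocampheylborane, C=CCB([C@@H]1C[C@@H]2C[C@H]([C@H]1C)C2(C)C)[C@@H]1C[C@@H]2C[C@H]([C@H]1C)C2(C)C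
Why: Brown allylboration through a closed chair; the reagent derived from (+)-α-pinene delivers the allyl group to the Si face of the aldehyde, which is also the Felkin–Anh face (matched pair), so C9 (S) forms syn to the C10 methyl group.

Step 5
Reactants: 6 homoallylic alcohol
Product: 7 tert-butyl (3S,4S)-4-[(tert-butyldimethylsilyl)oxy]-3-methylhept-6-enoate
Conditions: tBuMe2SiCl, imidazole, DMAP (cat.), DMF, rt
Reagents that add atoms: tert-butyl(chloro)dimethylsilane, CC(C)(C)[Si](C)(C)Cl
Why: Standard silylation; done promptly so that the γ-hydroxy ester cannot lactonise, and without a silyl triflate, which could cleave the tert-butyl ester.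

Step 6
Reactants: 8 2-methylidenepropane-1,3-diol
Product: 9 2-{[(tert-butyldimethylsilyl)oxy]methyl}prop-2-en-1-ol
Conditions: NaH (1.0 equiv), THF, 0 °C; then tBuMe2SiCl
Reagents that add atoms: tert-butyl(chloro)dimethylsilane, CC(C)(C)[Si](C)(C)Cl
Why: Monosilylation of a symmetrical diol through its poorly soluble monosodium alkoxide.

Step 7
Reactants: 9 allylic alcohol
Product: 10 2-{[(tert-butyldimethylsilyl)oxy]methyl}prop-2-enal
Conditions: MnO2, CH2Cl2, rt
Reagents that add atoms: none
Why: Selective oxidation of a primary allylic alcohol to the enal with MnO2.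

Step 8
Reactants: 7 terminal alkene; 10 2-substituted acrolein
Product: 11 tert-butyl (3S,4S,6E)-4-[(tert-butyldimethylsilyl)oxy]-7-{[(tert-butyldimethylsilyl)oxy]methyl}-3-methyl-8-oxooct-6-enoate
Conditions: second-generation Hoveyda–Grubbs catalyst RuCl2(H2IMes)(=CH-C6H4-2-OiPr) (5 mol%), 10 (3 equiv), CH2Cl2, 40 °C
Reagents that add atoms: none
Why: Cross-metathesis of a terminal alkene with a 2-substituted acrolein, as with methacrolein; the trisubstituted enal should form with C8 trans to the formyl group (E), which fixes the geometry of the later allyl unit.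

Step 9
Reactants: 11 enal
Product: 12 tert-butyl (3S,4S,6Z)-4-[(tert-butyldimethylsilyl)oxy]-7-{[(tert-butyldimethylsilyl)oxy]methyl}-8-hydroxy-3-methyloct-6-enoate
Conditions: NaBH4, CeCl3·7H2O, MeOH, −40 °C
Reagents that add atoms: none
Why: Luche reduction; 1,2-selective for the enal and without effect on the tert-butyl ester.

Step 10
Reactants: 12 allylic alcohol
Product: 13 tert-butyl (3S,4S,6E)-4-[(tert-butyldimethylsilyl)oxy]-7-{[(tert-butyldimethylsilyl)oxy]methyl}-8-chloro-3-methyloct-6-enoate
Conditions: N-chlorosuccinimide, Me2S, CH2Cl2, −20 → 0 °C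
Reagents that add atoms: N-chlorosuccinimide, O=C1CCC(=O)N1Cl
Why: Corey–Kim chlorination of a primary allylic alcohol; direct displacement at the primary carbon should leave the alkene position and geometry unchanged.

Step 11
Reactants: 13 allylic chloride
Product: 14 tert-butyl (3S,4S,6E)-4-[(tert-butyldimethylsilyl)oxy]-7-{[(tert-butyldimethylsilyl)oxy]methyl}-3-methyl-8-(trichlorosilyl)oct-6-enoate
Conditions: HSiCl3, CuCl (5 mol%), iPr2NEt, Et2O, rt; filtered under argon, used crude
Reagents that add atoms: trichlorosilane, Cl[SiH](Cl)Cl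
Why: Copper-catalysed silylation of a primary allylic chloride with trichlorosilane and an amine base; it proceeds at the chloride-bearing carbon with retention of the alkene geometry, so the silicon-bearing carbon stays trans to C8.

Step 12
Reactants: 15 prop-2-yn-1-ol
Product: 16 (2Z)-3-iodo-2-methylprop-2-en-1-ol
Conditions: MeMgBr, CuI (10 mol%), THF, −10 °C → rt; then I2, −20 °C
Reagents that add atoms: methylmagnesium bromide, C[Mg]Br; iodine, II
Why: Copper-catalysed anti carbomagnesiation of the propargylic alkoxide through a five-membered chelate, then iodinolysis with retention; iodine ends cis to the hydroxymethyl group, which is the Z geometry needed at C4=C5.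

Step 13
Reactants: 16 iodo alcohol
Product: 17 (2Z)-3-iodo-2-methylprop-2-enal
Conditions: MnO2, CH2Cl2, 0 °C, in the dark; used at once
Reagents that add atoms: none
Why: MnO2 oxidation of the allylic alcohol; neutral conditions and low temperature should prevent Z-to-E isomerisation.

Step 14
Reactants: 18 (4-methoxyphenyl)methanol
Product: 19 [(4-methoxyphenyl)methoxy]trimethylsilane
Conditions: (Me3Si)2NH, Me3SiCl (cat.), neat, rt
Reagents that add atoms: hexamethyldisilazane, C[Si](C)(C)N[Si](C)(C)C
Why: Silylation of a primary alcohol with hexamethyldisilazane; ammonia is the only by-product.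

Step 15
Reactants: 17 Z iodo enal; 19 silyl ether (two equivalents are consumed)
Product: 20 (1Z)-1-iodo-3,3-bis[(4-methoxyphenyl)methoxy]-2-methylprop-1-ene
Conditions: 19 (2.2 equiv), Me3SiOTf (5 mol%), CH2Cl2, −78 °C; pyridine quench
Reagents that add atoms: [(4-methoxyphenyl)methoxy]trimethylsilane (the second equivalent of 19), COc1ccc(CO[Si](C)(C)C)cc1
Why: Noyori acetalisation; two molecules of the alkoxysilane each deliver one 4-methoxybenzyloxy group to the carbonyl carbon, and the carbonyl oxygen leaves as hexamethyldisiloxane. Aprotic and at −78 °C, the method converts enals into acetals without conjugate addition or alkene isomerisation.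

Step 16
Reactants: 20 alkenyl iodide
Product: 21 (2Z)-4,4-bis[(4-methoxyphenyl)methoxy]-3-methylbut-2-enal
Conditions: tBuLi (2.1 equiv), Et2O, −78 °C; DMF, −78 → −40 °C; aq. NH4Cl
Reagents that add atoms: N,N-dimethylformamide, CN(C)C=O
Why: Iodine–lithium exchange with retention of alkene geometry, then formylation; Z-3,3-dialkoxypropenyllithium reagents are configurationally stable at −78 °C.

Step 17
Reactants: 14 allyltrichlorosilane; 21 Z enal
Product: 22 tert-butyl (3S,4S,6S,7R,8Z)-4-[(tert-butyldimethylsilyl)oxy]-6-{3-[(tert-butyldimethylsilyl)oxy]prop-1-en-2-yl}-7-hydroxy-10,10-bis[(4-methoxyphenyl)methoxy]-3,9-dimethyldec-8-enoate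
Conditions: (R,R)-2,2′-bipyrrolidine-derived bisphosphoramide with a pentane-1,5-diyl tether (10 mol%), iPr2NEt, CH2Cl2, −78 °C; then sat. aq. NaHCO3
Reagents that add atoms: none
Why: Lewis-base-catalysed addition of a γ-substituted allyltrichlorosilane to a conjugated aldehyde through a closed chair at hexacoordinate silicon; with C8 trans to the silicon-bearing carbon, C8 sits equatorial and the C6/C7 relationship is anti. The chiral catalyst is chosen to deliver C7 to the Si face of the aldehyde, which gives 6R and therefore 7S. The exocyclic C11=C13 alkene and the C12 silyl ether arise in the same step.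

Step 18
Reactants: 22 C6 alcohol
Product: 23 tert-butyl (3S,4S,6S,7R,8Z)-4-[(tert-butyldimethylsilyl)oxy]-6-{3-[(tert-butyldimethylsilyl)oxy]prop-1-en-2-yl}-10,10-bis[(4-methoxyphenyl)methoxy]-3,9-dimethyl-7-[(triethylsilyl)oxy]dec-8-enoate
Conditions: Et3SiCl, imidazole, DMAP (cat.), DMF, 0 °C → rt
Reagents that add atoms: chlorotriethylsilane, CC[Si](Cl)(CC)CC
Why: Silylation under basic conditions, which the acetal and the tert-butyl ester tolerate; the triethylsilyl group makes C6–O a non-leaving group and can later be removed beside the C9 silyl ether.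

Step 19
Reactants: 23 allyl acetal
Product: 24 tert-butyl (3S,4S,6S,7R,8R,9E)-4-[(tert-butyldimethylsilyl)oxy]-6-{3-[(tert-butyldimethylsilyl)oxy]prop-1-en-2-yl}-10-[(4-methoxyphenyl)methoxy]-3,9-dimethyl-8-(4,4,5,5-tetramethyl-1,3,2-dioxaborolan-2-yl)-7-[(triethylsilyl)oxy]dec-9-enoate
Conditions: CuCl (10 mol%), (R,R)-QuinoxP* (10 mol%), KOtBu (20 mol%), B2pin2 (1.5 equiv), THF, 0 °C
Reagents that add atoms: bis(pinacolato)diboron, CC1(C)OB(OC1(C)C)B1OC(C)(C)C(C)(C)O1
Why: Copper-catalysed γ-selective boryl substitution of an allyl acetal, known for linear and carbocyclic allyl acetals; boryl-copper adds syn across C4=C5 with boron on C5, and loss of one alkoxide from C3 gives the E enol ether. Allylic 1,3-strain in the Z alkene holds C6–H in the alkene plane, so the faces differ by OSiEt3 against C7; attack anti to the C6–O bond (Re face of C5) gives 5R, and the ligand antipode is chosen to reinforce it.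

Step 20
Reactants: 24 allylboronate ester
Product: 25 (3S,4S,6S,7R,8R,9E)-4-[(tert-butyldimethylsilyl)oxy]-6-{3-[(tert-butyldimethylsilyl)oxy]prop-1-en-2-yl}-10-[(4-methoxyphenyl)methoxy]-3,9-dimethyl-8-(4,4,5,5-tetramethyl-1,3,2-dioxaborolan-2-yl)-7-[(triethylsilyl)oxy]dec-9-enal
Conditions: iBu2AlH (1.2 equiv), toluene, −78 °C; MeOH; aq. potassium sodium tartrate (KNaC4H4O6), 0 °C; kept cold and dilute, used at once
Reagents that add atoms: none
Why: Partial reduction of a tert-butyl ester; the tetrahedral aluminium intermediate is stable at −78 °C and releases the C2 aldehyde only on neutral work-up, conditions the pinacol boronate and the enol ether tolerate.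

Step 21
Reactants: 25 aldehyde with C5 pinacol boronate and E enol ether
Product: 27 (2R,3S,4Z,6R,7S,9S,10S)-9-[(tert-butyldimethylsilyl)oxy]-7-{3-[(tert-butyldimethylsilyl)oxy]prop-1-en-2-yl}-3-[(4-methoxyphenyl)methoxy]-4,10-dimethyl-6-[(triethylsilyl)oxy]cyclodec-4-en-2-ol, via borate ester 26 (not isolated)
Conditions: toluene, 70 °C, syringe-pump addition to a final 1 mM; then aq. NaHCO3, rt
Reagents that add atoms: none
Why: Proposed new method: the vacant orbital on boron in 25 accepts the aldehyde oxygen, and inside the resulting six-membered chair (B, O, C2, C3, C4, C5) the C2–C3 bond is made as the C5–B bond is given up, so that boron ends on oxygen and the alkene on C4=C5; the closest known reactions are intermolecular additions of α-substituted (E)-γ-alkoxyallyl pinacolboronates to aldehydes and intramolecular allylborations that close five- to seven-membered rings. The ten-membered carbocycle closes by this one C–C bond, exo with respect to the carbonyl group and with the whole allyl unit C3–C4–C5 taken into the ring; the tether C1–C10–C9–C8–C7–C6 joins the aldehyde carbon to the boron-bearing carbon and so spans the 1,4-positions of the chair. C3 is controlled by the E enol ether, which places the 4-methoxybenzyloxy group equatorial, and C2 by the equatorial aldehyde chain C1, which together give the anti relationship. The absolute sense of both centres comes from C5 (R) by suprafacial 1,3-transfer with C6 axial, the arrangement favoured by the C4 methyl group (1,2-strain with an equatorial C6) and by the pinacol ester. Axial C6 also gives the Z alkene, the less strained geometry in a cyclodecene, and the tether bridges an axial C6 and an equatorial C1 without forcing a boat. The step needs ring closure to outrun oligomerisation, which high dilution, slow addition and the low intermolecular reactivity of γ-alkoxyallyl pinacolboronates should secure. Hydrolysis of borate 26 frees C2–OH while C3 stays protected.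

Step 22
Reactants: 27 cyclodecenol
Product: 28 C2 acetate of 27
Conditions: Ac2O, pyridine, DMAP (cat.), CH2Cl2, 0 °C → rt
Reagents that add atoms: acetic anhydride, CC(=O)OC(C)=O
Why: Acetylation of the only free hydroxyl; no selectivity is asked for.

Step 23
Reactants: 28 acetate
Product: 29 C6,C12-diol (C2 acetate, C3 4-methoxybenzyl ether, C9 tert-butyldimethylsilyl ether)
Conditions: HF·pyridine, pyridine, THF, 0 °C
Reagents that add atoms: none
Why: Graded desilylation; the primary allylic tert-butyldimethylsilyl ether and the secondary triethylsilyl ether are cleaved well before the hindered secondary tert-butyldimethylsilyl ether on C9, and the acetate and benzyl ether are stable to buffered fluoride.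

Step 24
Reactants: 29 2-methylene-1,4-diol
Product: 31 (2R,3S,4Z,6R,7S,9S,10S)-2-acetoxy-9-[(tert-butyldimethylsilyl)oxy]-3-[(4-methoxyphenyl)methoxy]germacra-4,11(13)-dien-12,6-olide, via lactol 30 (not isolated)
Conditions: TEMPO (20 mol%), PhI(OAc)2 (3 equiv), CH2Cl2, rt
Reagents that add atoms: none
Why: TEMPO-mediated oxidative lactonisation; the primary allylic alcohol is oxidised first, the enal is trapped by C6–OH as the five-membered lactol, and this is oxidised on to the α-methylene lactone. With C9 still silylated, no six-membered lactone can form.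

Step 25
Reactants: 31 lactone
Product: 32 C9 alcohol (C2 acetate, C3 4-methoxybenzyl ether)
Conditions: HF·pyridine, THF, rt
Reagents that add atoms: none
Why: Fluoride-mediated cleavage of the remaining silyl ether under mildly acidic conditions, which spare the acetate, the benzyl ether and the methylene lactone.

Step 26
Reactants: 32 C9 alcohol
Product: 33 C9 angelate (C2 acetate, C3 4-methoxybenzyl ether)
Conditions: angelic acid, 2,4,6-trichlorobenzoyl chloride, Et3N, toluene, rt; then 32, 75 °C
Reagents that add atoms: angelic acid, C/C=C(/C)C(=O)O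
Why: Yamaguchi-type esterification through the mixed anhydride; this protocol acylates hindered secondary alcohols with angelic acid without the Z-to-E isomerisation that carbodiimide methods with nucleophilic catalysts cause.

Step 27
Reactants: 33 4-methoxybenzyl ether
Product: 34 (2R,3S,4Z,6R,7S,9S,10S)-2-acetoxy-3-hydroxy-9-{[(2Z)-2-methylbut-2-enoyl]oxy}germacra-4,11(13)-dien-12,6-olide (CNP0122017.1)
Conditions: DDQ, CH2Cl2/pH 7 buffer, 0 °C
Reagents that add atoms: none
Why: Oxidative cleavage of the 4-methoxybenzyl ether under neutral conditions; the electron-poor alkenes are inert to the quinone, and the absence of base prevents acetate migration to the freed C3 hydroxyl.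

## Compound list

1 | (4R)-4-benzyl-3-propanoyl-1,3-oxazolidin-2-one | CCC(=O)N1[C@H](Cc2ccccc2)COC1=O | starting material
2 | tert-butyl bromoacetate | CC(C)(C)OC(=O)CBr | starting material
3 | tert-butyl (3S)-4-[(4R)-4-benzyl-2-oxo-1,3-oxazolidin-3-yl]-3-methyl-4-oxobutanoate | CC(C)(C)OC(=O)C[C@H](C)C(=O)N1[C@H](Cc2ccccc2)COC1=O | intermediate
4 | tert-butyl (3S)-4-hydroxy-3-methylbutanoate | CC(C)(C)OC(=O)C[C@H](C)CO | intermediate
5 | tert-butyl (3S)-3-methyl-4-oxobutanoate | CC(C)(C)OC(=O)C[C@H](C)C=O | intermediate
6 | tert-butyl (3S,4S)-4-hydroxy-3-methylhept-6-enoate | CC(C)(C)OC(=O)C[C@H](C)[C@@H](O)CC=C | intermediate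
7 | tert-butyl (3S,4S)-4-[(tert-butyldimethylsilyl)oxy]-3-methylhept-6-enoate | CC(C)(C)OC(=O)C[C@H](C)[C@@H](O[Si](C)(C)C(C)(C)C)CC=C | intermediate
8 | 2-methylidenepropane-1,3-diol | C=C(CO)CO | starting material
9 | 2-{[(tert-butyldimethylsilyl)oxy]methyl}prop-2-en-1-ol | C=C(CO)CO[Si](C)(C)C(C)(C)C | intermediate
10 | 2-{[(tert-butyldimethylsilyl)oxy]methyl}prop-2-enal | C=C(C=O)CO[Si](C)(C)C(C)(C)C | intermediate
11 | tert-butyl (3S,4S,6E)-4-[(tert-butyldimethylsilyl)oxy]-7-{[(tert-butyldimethylsilyl)oxy]methyl}-3-methyl-8-oxooct-6-enoate | CC(C)(C)OC(=O)C[C@H](C)[C@@H](O[Si](C)(C)C(C)(C)C)C/C=C(/C=O)CO[Si](C)(C)C(C)(C)C | intermediate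
12 | tert-butyl (3S,4S,6Z)-4-[(tert-butyldimethylsilyl)oxy]-7-{[(tert-butyldimethylsilyl)oxy]methyl}-8-hydroxy-3-methyloct-6-enoate | CC(C)(C)OC(=O)C[C@H](C)[C@@H](O[Si](C)(C)C(C)(C)C)C/C=C(/CO)CO[Si](C)(C)C(C)(C)C | intermediate
13 | tert-butyl (3S,4S,6E)-4-[(tert-butyldimethylsilyl)oxy]-7-{[(tert-butyldimethylsilyl)oxy]methyl}-8-chloro-3-methyloct-6-enoate | CC(C)(C)OC(=O)C[C@H](C)[C@@H](O[Si](C)(C)C(C)(C)C)C/C=C(/CCl)CO[Si](C)(C)C(C)(C)C | intermediate
14 | tert-butyl (3S,4S,6E)-4-[(tert-butyldimethylsilyl)oxy]-7-{[(tert-butyldimethylsilyl)oxy]methyl}-3-methyl-8-(trichlorosilyl)oct-6-enoate | CC(C)(C)OC(=O)C[C@H](C)[C@@H](O[Si](C)(C)C(C)(C)C)C/C=C(/C[Si](Cl)(Cl)Cl)CO[Si](C)(C)C(C)(C)C | intermediate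
15 | prop-2-yn-1-ol | C#CCO | starting material
16 | (2Z)-3-iodo-2-methylprop-2-en-1-ol | OC/C(C)=C\I | intermediate
17 | (2Z)-3-iodo-2-methylprop-2-enal | O=C/C(C)=C\I | intermediate
18 | (4-methoxyphenyl)methanol | COc1ccc(CO)cc1 | starting material
19 | [(4-methoxyphenyl)methoxy]trimethylsilane | COc1ccc(CO[Si](C)(C)C)cc1 | intermediate
20 | (1Z)-1-iodo-3,3-bis[(4-methoxyphenyl)methoxy]-2-methylprop-1-ene | COc1ccc(COC(OCc2ccc(OC)cc2)/C(C)=C\I)cc1 | intermediate
21 | (2Z)-4,4-bis[(4-methoxyphenyl)methoxy]-3-methylbut-2-enal | COc1ccc(COC(OCc2ccc(OC)cc2)/C(C)=C\C=O)cc1 | intermediate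
22 | tert-butyl (3S,4S,6S,7R,8Z)-4-[(tert-butyldimethylsilyl)oxy]-6-{3-[(tert-butyldimethylsilyl)oxy]prop-1-en-2-yl}-7-hydroxy-10,10-bis[(4-methoxyphenyl)methoxy]-3,9-dimethyldec-8-enoate | CC(C)(C)OC(=O)C[C@H](C)[C@@H](O[Si](C)(C)C(C)(C)C)C[C@@H](C(=C)CO[Si](C)(C)C(C)(C)C)[C@H](O)/C=C(/C)C(OCc1ccc(OC)cc1)OCc1ccc(OC)cc1 | intermediate
23 | tert-butyl (3S,4S,6S,7R,8Z)-4-[(tert-butyldimethylsilyl)oxy]-6-{3-[(tert-butyldimethylsilyl)oxy]prop-1-en-2-yl}-10,10-bis[(4-methoxyphenyl)methoxy]-3,9-dimethyl-7-[(triethylsilyl)oxy]dec-8-enoate | CC(C)(C)OC(=O)C[C@H](C)[C@@H](O[Si](C)(C)C(C)(C)C)C[C@@H](C(=C)CO[Si](C)(C)C(C)(C)C)[C@H](O[Si](CC)(CC)CC)/C=C(/C)C(OCc1ccc(OC)cc1)OCc1ccc(OC)cc1 | intermediate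
24 | tert-butyl (3S,4S,6S,7R,8R,9E)-4-[(tert-butyldimethylsilyl)oxy]-6-{3-[(tert-butyldimethylsilyl)oxy]prop-1-en-2-yl}-10-[(4-methoxyphenyl)methoxy]-3,9-dimethyl-8-(4,4,5,5-tetramethyl-1,3,2-dioxaborolan-2-yl)-7-[(triethylsilyl)oxy]dec-9-enoate | CC(C)(C)OC(=O)C[C@H](C)[C@@H](O[Si](C)(C)C(C)(C)C)C[C@@H](C(=C)CO[Si](C)(C)C(C)(C)C)[C@H](O[Si](CC)(CC)CC)[C@H](B1OC(C)(C)C(C)(C)O1)/C(C)=C/OCc1ccc(OC)cc1 | intermediate
25 | (3S,4S,6S,7R,8R,9E)-4-[(tert-butyldimethylsilyl)oxy]-6-{3-[(tert-butyldimethylsilyl)oxy]prop-1-en-2-yl}-10-[(4-methoxyphenyl)methoxy]-3,9-dimethyl-8-(4,4,5,5-tetramethyl-1,3,2-dioxaborolan-2-yl)-7-[(triethylsilyl)oxy]dec-9-enal | O=CC[C@H](C)[C@@H](O[Si](C)(C)C(C)(C)C)C[C@@H](C(=C)CO[Si](C)(C)C(C)(C)C)[C@H](O[Si](CC)(CC)CC)[C@H](B1OC(C)(C)C(C)(C)O1)/C(C)=C/OCc1ccc(OC)cc1 | intermediate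
26 | O-(4,4,5,5-tetramethyl-1,3,2-dioxaborolan-2-yl) ether of 27 at C2 (germacrane locants) | CC[Si](CC)(CC)O[C@@H]1/C=C(/C)[C@H](OCc2ccc(OC)cc2)[C@H](OB2OC(C)(C)C(C)(C)O2)C[C@H](C)[C@@H](O[Si](C)(C)C(C)(C)C)C[C@H]1C(=C)CO[Si](C)(C)C(C)(C)C | intermediate
27 | (2R,3S,4Z,6R,7S,9S,10S)-9-[(tert-butyldimethylsilyl)oxy]-7-{3-[(tert-butyldimethylsilyl)oxy]prop-1-en-2-yl}-3-[(4-methoxyphenyl)methoxy]-4,10-dimethyl-6-[(triethylsilyl)oxy]cyclodec-4-en-2-ol (germacrane locants) | CC[Si](CC)(CC)O[C@@H]1/C=C(/C)[C@H](OCc2ccc(OC)cc2)[C@H](O)C[C@H](C)[C@@H](O[Si](C)(C)C(C)(C)C)C[C@H]1C(=C)CO[Si](C)(C)C(C)(C)C | intermediate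
28 | (2R,3S,4Z,6R,7S,9S,10S)-9-[(tert-butyldimethylsilyl)oxy]-7-{3-[(tert-butyldimethylsilyl)oxy]prop-1-en-2-yl}-3-[(4-methoxyphenyl)methoxy]-4,10-dimethyl-6-[(triethylsilyl)oxy]cyclodec-4-en-2-yl acetate (germacrane locants) | CC[Si](CC)(CC)O[C@@H]1/C=C(/C)[C@H](OCc2ccc(OC)cc2)[C@H](OC(C)=O)C[C@H](C)[C@@H](O[Si](C)(C)C(C)(C)C)C[C@H]1C(=C)CO[Si](C)(C)C(C)(C)C | intermediate
29 | (2R,3S,4Z,6R,7S,9S,10S)-9-[(tert-butyldimethylsilyl)oxy]-6-hydroxy-7-(3-hydroxyprop-1-en-2-yl)-3-[(4-methoxyphenyl)methoxy]-4,10-dimethylcyclodec-4-en-2-yl acetate (germacrane locants) | O[C@@H]1/C=C(/C)[C@H](OCc2ccc(OC)cc2)[C@H](OC(C)=O)C[C@H](C)[C@@H](O[Si](C)(C)C(C)(C)C)C[C@H]1C(=C)CO | intermediate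
30 | 6,12-lactol of 29: 12-hydroxy-6,12-epoxy compound with C2 acetate, C3 4-methoxybenzyl ether, C9 tert-butyldimethylsilyl ether, C11=C13 methylene (both C12 epimers) | C=C1C(O)O[C@@H]2/C=C(/C)[C@H](OCc3ccc(OC)cc3)[C@H](OC(C)=O)C[C@H](C)[C@@H](O[Si](C)(C)C(C)(C)C)C[C@@H]12 | intermediate
31 | (2R,3S,4Z,6R,7S,9S,10S)-2-acetoxy-9-[(tert-butyldimethylsilyl)oxy]-3-[(4-methoxyphenyl)methoxy]germacra-4,11(13)-dien-12,6-olide | C=C1C(=O)O[C@@H]2/C=C(/C)[C@H](OCc3ccc(OC)cc3)[C@H](OC(C)=O)C[C@H](C)[C@@H](O[Si](C)(C)C(C)(C)C)C[C@@H]12 | intermediate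
32 | (2R,3S,4Z,6R,7S,9S,10S)-2-acetoxy-9-hydroxy-3-[(4-methoxyphenyl)methoxy]germacra-4,11(13)-dien-12,6-olide | C=C1C(=O)O[C@@H]2/C=C(/C)[C@H](OCc3ccc(OC)cc3)[C@H](OC(C)=O)C[C@H](C)[C@@H](O)C[C@@H]12 | intermediate
33 | (2R,3S,4Z,6R,7S,9S,10S)-2-acetoxy-3-[(4-methoxyphenyl)methoxy]-9-{[(2Z)-2-methylbut-2-enoyl]oxy}germacra-4,11(13)-dien-12,6-olide | C=C1C(=O)O[C@@H]2/C=C(/C)[C@H](OCc3ccc(OC)cc3)[C@H](OC(C)=O)C[C@H](C)[C@@H](OC(=O)/C(C)=C\C)C[C@@H]12 | intermediate
34 | (2R,3S,4Z,6R,7S,9S,10S)-2-acetoxy-3-hydroxy-9-{[(2Z)-2-methylbut-2-enoyl]oxy}germacra-4,11(13)-dien-12,6-olide (CNP0122017.1) | C=C1C(=O)O[C@@H]2/C=C(/C)[C@H](O)[C@H](OC(C)=O)C[C@H](C)[C@@H](OC(=O)/C(C)=C\C)C[C@@H]12 | target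

## Step count and least certain steps

Total: 27 steps. Longest linear sequence: 20 steps (steps 1–5, 8–11, 17–27).

**Step 21 (key step).** Intermolecular allylboration may outrun ring closure, because the bicyclic transition state of a ten-membered ring is strained and no such closure is known. Reaction through a boat, or through the chair with C6 equatorial, would give the syn diol or the E alkene. On prolonged heating the C6 silyloxy group and boron could also be lost by β-elimination. Fallback with known chemistry: the ring is closed at C4=C5 instead, and C2–C3 is made between two molecules. The sequence sets out from 14, which is added to acrolein under the conditions of step 17 to give the C6 vinyl carbinol F1; silylation with Et3SiCl gives the triethylsilyl ether F2, and iBu2AlH reduction gives the aldehyde F3. In parallel, methacrolein is acetalised with two equivalents of 19 (Me3SiOTf) to the bis(4-methoxybenzyl) acetal F4, which is borylated (CuCl, Xantphos, KOtBu, B2pin2) to the achiral (E)-γ-alkoxy-β-methylallylboronate F5. F3 and F5 combine in an intermolecular allylboration to give the anti diene F6; the catalyst is the chiral phosphoric acid TRIP (3,3′-bis(2,4,6-triisopropylphenyl)-1,1′-binaphthyl-2,2′-diyl hydrogen phosphate), in the antipode that favours Si-face attack at C2. Ring-closing metathesis of F6 with the second-generation Grubbs catalyst RuCl2(H2IMes)(PCy3)(=CHPh) under high dilution returns to the route at 27.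

**Step 19.** Facial selection at C5 may be poor if the ligand and the C6 stereocentre oppose each other. Borylcupration of a hindered trisubstituted alkene may be slow enough for the C11=C13 alkene to compete. Fallback without a C5 stereocentre: 23 is reduced with iBu2AlH to the aldehyde acetal F7. CrCl2 with Me3SiI then turns the allyl acetal into a γ-alkoxyallylchromium species (divalent chromium inserts into the α-iodo ether), which adds to the C2 aldehyde within the molecule under high dilution. Such reagents add anti, and the route is rejoined at 27.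

**Step 17.** The Lewis-acidic silicon species may ionise the bis(4-methoxybenzyl) acetal, and a 2,3-disubstituted allylsilane may react with lower facial selectivity than simple crotyl reagents. Fallback: Nozaki–Hiyama–Kishi-type allylation. Chloride 13 is converted with CrCl2 into the allylchromium reagent in the presence of a chiral sulfonamide ligand and added to 21. Allylchromium reagents equilibrate and add anti through a chair, and the route is rejoined at 22. No new isolated compound is involved.

**Step 20.** Over-reduction to the primary alcohol may occur, and allylboration between molecules may begin during work-up while the aldehyde is concentrated. Fallback: 24 is reduced fully with excess iBu2AlH to the stable primary alcohol F8. F8 is oxidised with Dess–Martin periodinane in dilute, buffered CH2Cl2 immediately before the ring closure, returning to 25.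

**Step 26.** The angeloyl group may isomerise to the tigloyl group during acylation of the hindered C9 hydroxyl, and the amine may add to the methylene lactone. Fallback: 32 is esterified (DCC, DMAP) with 2-[bis(2,2,2-trifluoroethoxy)phosphoryl]propanoic acid to the phosphonate ester F9. A Still–Gennari olefination with acetaldehyde (KN(SiMe3)2, 18-crown-6, THF, −78 °C) then builds the Z alkene on the substrate and returns to 33.

## Further compounds

F1 | step 21 | tert-butyl (3S,4S,6S,7R)-4-[(tert-butyldimethylsilyl)oxy]-6-{3-[(tert-butyldimethylsilyl)oxy]prop-1-en-2-yl}-7-hydroxy-3-methylnon-8-enoate | CC(C)(C)OC(=O)C[C@H](C)[C@@H](O[Si](C)(C)C(C)(C)C)C[C@@H](C(=C)CO[Si](C)(C)C(C)(C)C)[C@H](O)C=C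
F2 | step 21 | tert-butyl (3S,4S,6S,7R)-4-[(tert-butyldimethylsilyl)oxy]-6-{3-[(tert-butyldimethylsilyl)oxy]prop-1-en-2-yl}-3-methyl-7-[(triethylsilyl)oxy]non-8-enoate | CC(C)(C)OC(=O)C[C@H](C)[C@@H](O[Si](C)(C)C(C)(C)C)C[C@@H](C(=C)CO[Si](C)(C)C(C)(C)C)[C@H](O[Si](CC)(CC)CC)C=C
F3 | step 21 | (3S,4S,6S,7R)-4-[(tert-butyldimethylsilyl)oxy]-6-{3-[(tert-butyldimethylsilyl)oxy]prop-1-en-2-yl}-3-methyl-7-[(triethylsilyl)oxy]non-8-enal | O=CC[C@H](C)[C@@H](O[Si](C)(C)C(C)(C)C)C[C@@H](C(=C)CO[Si](C)(C)C(C)(C)C)[C@H](O[Si](CC)(CC)CC)C=C
F4 | step 21 | 3,3-bis[(4-methoxyphenyl)methoxy]-2-methylprop-1-ene | C=C(C)C(OCc1ccc(OC)cc1)OCc1ccc(OC)cc1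
F5 | step 21 | 2-{(2E)-3-[(4-methoxyphenyl)methoxy]-2-methylprop-2-en-1-yl}-4,4,5,5-tetramethyl-1,3,2-dioxaborolane | COc1ccc(CO/C=C(\C)CB2OC(C)(C)C(C)(C)O2)cc1
F6 | step 21 | open-chain diene (germacrane locants 2R,3S,6R,7S,9S,10S): C2 alcohol, C3 4-methoxybenzyl ether bearing the C4 isopropenyl group, C6 triethylsilyl ether bearing the C5 vinyl group, C9 and C12 tert-butyldimethylsilyl ethers | C=C(C)[C@H](OCc1ccc(OC)cc1)[C@H](O)C[C@H](C)[C@@H](O[Si](C)(C)C(C)(C)C)C[C@@H](C(=C)CO[Si](C)(C)C(C)(C)C)[C@H](O[Si](CC)(CC)CC)C=C
F7 | step 19 | (3S,4S,6S,7R,8Z)-4-[(tert-butyldimethylsilyl)oxy]-6-{3-[(tert-butyldimethylsilyl)oxy]prop-1-en-2-yl}-10,10-bis[(4-methoxyphenyl)methoxy]-3,9-dimethyl-7-[(triethylsilyl)oxy]dec-8-enal | O=CC[C@H](C)[C@@H](O[Si](C)(C)C(C)(C)C)C[C@@H](C(=C)CO[Si](C)(C)C(C)(C)C)[C@H](O[Si](CC)(CC)CC)/C=C(/C)C(OCc1ccc(OC)cc1)OCc1ccc(OC)cc1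
F0 | step 17 | none | none
F8 | step 20 | (3S,4S,6S,7R,8R,9E)-4-[(tert-butyldimethylsilyl)oxy]-6-{3-[(tert-butyldimethylsilyl)oxy]prop-1-en-2-yl}-10-[(4-methoxyphenyl)methoxy]-3,9-dimethyl-8-(4,4,5,5-tetramethyl-1,3,2-dioxaborolan-2-yl)-7-[(triethylsilyl)oxy]dec-9-en-1-ol | OCC[C@H](C)[C@@H](O[Si](C)(C)C(C)(C)C)C[C@@H](C(=C)CO[Si](C)(C)C(C)(C)C)[C@H](O[Si](CC)(CC)CC)[C@H](B1OC(C)(C)C(C)(C)O1)/C(C)=C/OCc1ccc(OC)cc1
F9 | step 26 | C9 2-[bis(2,2,2-trifluoroethoxy)phosphoryl]propanoate of 32 (both epimers at the phosphonate-bearing carbon) | C=C1C(=O)O[C@@H]2/C=C(/C)[C@H](OCc3ccc(OC)cc3)[C@H](OC(C)=O)C[C@H](C)[C@@H](OC(=O)C(C)P(=O)(OCC(F)(F)F)OCC(F)(F)F)C[C@@H]12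
A1 | alternative 1 | ten-membered C9 ketone with Z C4=C5, C2/C3 acetonide, C6 tert-butyldimethylsilyl ether and C7 isopropenyl group | O=C1C[C@@H](C(C)=C)[C@H](O[Si](C)(C)C(C)(C)C)/C=C(/C)[C@@H]2OC(C)(C)O[C@@H]2C[C@@H]1C
A2 | alternative 2 | target skeleton with free C3 alcohol and C2 tert-butyldimethylsilyl ether (lactone and angelate in place) | C=C1C(=O)O[C@@H]2/C=C(/C)[C@H](O)[C@H](O[Si](C)(C)C(C)(C)C)C[C@H](C)[C@@H](OC(=O)/C(C)=C\C)C[C@@H]12
A3 | alternative 3 | cyclodecenol with free C6 alcohol, C2/C3 acetonide, C9 tert-butyldimethylsilyl ether and a 3-[(4-methoxyphenyl)methoxy]prop-1-en-2-yl branch on C7 | O[C@@H]1/C=C(/C)[C@@H]2OC(C)(C)O[C@@H]2C[C@H](C)[C@@H](O[Si](C)(C)C(C)(C)C)C[C@H]1C(=C)COCc1ccc(OC)cc1
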